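**Plan**
- Retrosynthesis: the two benzyl ethers come off first; then C2–C3 of ring C is cut, which turns the chromanone into a 4-ylidene-1,3-benzodioxine whose C2 is an acetal carbon between O1 and the enol oxygen of the aryl ketone. The two acetal C–O bonds, the ester C–O bond and the α-C–O bond of the ketone are cut last.
- Enabling feature: C2 is benzylic, bonded to O1 and C3, and β to the C4 ketone, so ring C is an O1-stabilised benzylic cation at C2 joined to the C3 enol carbon of the ring A aryl ketone.
- Forward: ring A is bought as 2',4',6'-trihydroxyacetophenone; α-hydroxylation and esterification place the C3 oxygen and the side chain; benzal bromide closes the 1,3-dioxine ring; an acid-induced oxygen-to-carbon shift turns it into ring C; hydrogenolysis finishes.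
- Stereochemistry: the side-chain centre comes from (R)-2-methylbutanoic acid, C2 is set by the chiral counter-anion in the rearrangement, and C3 follows as the trans (thermodynamic) isomer.

Key step: step 5

Assumption: the sense of induction of the binaphthyl N-triflylphosphoramide in this ion-pair recombination cannot be predicted with confidence; the catalyst enantiomer is chosen, on the result of the first run, to deliver the (2R,3R) series.

**Step 1**
Reactants: 1 2',4',6'-trihydroxyacetophenone
Product: 2 1-[2,4-bis(benzyloxy)-6-hydroxyphenyl]ethanone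
Conditions: BnBr (2.1 equiv), K2CO3, DMF, 60 °C
Reagents that add atoms: benzyl bromide, BrCc1ccccc1
Why: Williamson etherification should stop after two benzylations because the remaining ortho hydroxyl is hydrogen-bonded to the ketone and is by far the least nucleophilic of the three.

**Step 2**
Reactants: 2 1-[2,4-bis(benzyloxy)-6-hydroxyphenyl]ethanone
Product: 5 1-[2,4-bis(benzyloxy)-6-hydroxyphenyl]-2-hydroxyethanone, via bis-silyl enol ether 3 (not isolated), via bis-silyl α-silyloxy ketone 4 (not isolated)
Conditions: TMSOTf (2.4 equiv), Et3N, CH2Cl2, 0 °C; then mCPBA (1.05 equiv), NaHCO3, −20 °C; then 1 M HCl, THF, 0 °C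
Reagents that add atoms: mCPBA (3-chloroperoxybenzoic acid), OOC(=O)c1cccc(Cl)c1
Why: Rubottom oxidation: soft enolisation silylates the phenol and the methyl ketone, the silyl enol ether is epoxidised much faster than the alkoxyarene or the ketone (Baeyer–Villiger) reacts with one equivalent of peracid, and silyl migration followed by mild acid hydrolysis should give the ketol with the chelated phenol free.

**Step 3**
Reactants: 5 1-[2,4-bis(benzyloxy)-6-hydroxyphenyl]-2-hydroxyethanone; 6 (2R)-2-methylbutanoic acid
Product: 7 2-[2,4-bis(benzyloxy)-6-hydroxyphenyl]-2-oxoethyl (2R)-2-methylbutanoate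
Conditions: EDC·HCl (1.2 equiv), DMAP (0.1 equiv), CH2Cl2, 0 °C
Reagents that add atoms: none
Why: Steglich esterification should acylate the primary ketol hydroxyl, since the phenol is the same ketone-chelated, flanked hydroxyl that resisted alkylation in step 1, and carbodiimide activation does not epimerise the α-branched acid.

**Step 4**
Reactants: 7 2-[2,4-bis(benzyloxy)-6-hydroxyphenyl]-2-oxoethyl (2R)-2-methylbutanoate; 8 benzal bromide
Product: 10 (Z)-[5,7-bis(benzyloxy)-2-phenyl-4H-1,3-benzodioxin-4-ylidene]methyl (2R)-2-methylbutanoate, via α-bromobenzyl aryl ether 9 (not isolated)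
Conditions: Cs2CO3 (2.5 equiv), 8 (1.5 equiv), DMF, 4 Å MS, 50 °C
Reagents that add atoms: none
Why: Proposed new method: the cesium phenoxide of 7 displaces one bromide of 8 (Williamson step), ether 9 ionises to an aryloxy-stabilised benzylic cation that the neighbouring ketone oxygen captures in a six-membered ring, and carbonate removes the α-proton (acidified by the acyloxy group) of the resulting dioxinium ion to give the exocyclic enol ether with the acyloxy group turned away from the arene (Z); capture at oxygen is expected because the neutral ketone offers only its carbonyl lone pair and any enolate meets the hard α-halo ether at oxygen, the closest known reactions being base-mediated benzylidene acetal formation from diols or catechols with benzal halides and O-alkylation of ketone enolates by chloromethyl ethers.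

**Step 5**
Reactants: 10 (Z)-[5,7-bis(benzyloxy)-2-phenyl-4H-1,3-benzodioxin-4-ylidene]methyl (2R)-2-methylbutanoate (both epimers at the acetal carbon)
Product: 11 (2R,3R)-5,7-bis(benzyloxy)-4-oxo-2-phenylchroman-3-yl (2R)-2-methylbutanoate
Conditions: 3,3'-bis(2,4,6-triisopropylphenyl)-1,1'-binaphthyl-2,2'-diyl N-triflylphosphoramide (10 mol %, the antipode that furnishes the drawn configuration), toluene, 4 Å MS, −40 → 0 °C
Reagents that add atoms: none
Why: Proposed new method: the acid protonates the enol-ether oxygen, the acetal bond between C2 and that oxygen ionises to a planar 2-aryloxybenzylic oxocarbenium ion (stabilised by O1 and phenyl) held in a contact ion pair with the chiral phosphoramidate, which is also hydrogen-bonded to the liberated enol, and the enol carbon C3 adds to C2 before the partners separate, after which loss of the proton from the C4 oxocarbenium returns the acid. The closest known reactions are the Petasis–Ferrier rearrangement of 4-methylene-1,3-dioxanes to tetrahydropyran-4-ones under Me2AlCl and the chiral-phosphoric-acid-catalysed aza-Petasis–Ferrier rearrangement of hemiaminal vinyl ethers, neither shown for a benzo-fused enol acetal. Ring C closes in a 6-endo-trig (enol-endo) mode, fixed because the leaving oxygen and the nucleophilic carbon belong to the same enol. C2 is set by the counter-anion, which shields one face of the cation, and both acetal epimers give the same cation, so the step is enantioconvergent; C3 follows as the trans-diequatorial isomer, which is the thermodynamic one and can also be reached from any cis product by acid-mediated enolisation at C3. The step needs C–C recombination to outrun cation escape, hydrolysis and a racemic background path; the electron-rich 2,4-dialkoxyaryl enol, the non-polar solvent, low temperature and sieves are chosen to secure this.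

**Step 6**
Reactants: 11 (2R,3R)-5,7-bis(benzyloxy)-4-oxo-2-phenylchroman-3-yl (2R)-2-methylbutanoate
Product: 12 (2R,3R)-5,7-dihydroxy-4-oxo-2-phenylchroman-3-yl (2R)-2-methylbutanoate
Conditions: H2 (1 atm), 10% Pd/C, EtOAc, rt
Reagents that add atoms: none
Why: Hydrogenolysis of aryl benzyl ethers; the cyclic benzylic C2–O1 bond, the aryl ketone and the ester normally survive flavanone debenzylation when the reaction is stopped after two equivalents of H2, so no stereocentre is touched.

**Compound list**
1 | 2',4',6'-trihydroxyacetophenone | CC(=O)c1c(O)cc(O)cc1O | starting material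
2 | 1-[2,4-bis(benzyloxy)-6-hydroxyphenyl]ethanone | CC(=O)c1c(O)cc(OCc2ccccc2)cc1OCc1ccccc1 | intermediate
3 | bis-silyl enol ether: trimethylsilyl enol ether of 2 with the phenol also O-trimethylsilylated | C=C(O[Si](C)(C)C)c1c(O[Si](C)(C)C)cc(OCc2ccccc2)cc1OCc1ccccc1 | intermediate (not isolated)
4 | 1-{2,4-bis(benzyloxy)-6-[(trimethylsilyl)oxy]phenyl}-2-[(trimethylsilyl)oxy]ethanone | C[Si](C)(C)OCC(=O)c1c(O[Si](C)(C)C)cc(OCc2ccccc2)cc1OCc1ccccc1 | intermediate (not isolated)
5 | 1-[2,4-bis(benzyloxy)-6-hydroxyphenyl]-2-hydroxyethanone | OCC(=O)c1c(O)cc(OCc2ccccc2)cc1OCc1ccccc1 | intermediate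
6 | (2R)-2-methylbutanoic acid | CC[C@@H](C)C(=O)O | starting material
7 | 2-[2,4-bis(benzyloxy)-6-hydroxyphenyl]-2-oxoethyl (2R)-2-methylbutanoate | CC[C@@H](C)C(=O)OCC(=O)c1c(O)cc(OCc2ccccc2)cc1OCc1ccccc1 | intermediate
8 | benzal bromide, (dibromomethyl)benzene | BrC(Br)c1ccccc1 | starting material
9 | 2-{2,4-bis(benzyloxy)-6-[bromo(phenyl)methoxy]phenyl}-2-oxoethyl (2R)-2-methylbutanoate | CC[C@@H](C)C(=O)OCC(=O)c1c(OC(Br)c2ccccc2)cc(OCc2ccccc2)cc1OCc1ccccc1 | intermediate (not isolated)
10 | (Z)-[5,7-bis(benzyloxy)-2-phenyl-4H-1,3-benzodioxin-4-ylidene]methyl (2R)-2-methylbutanoate, both epimers at the acetal carbon | CC[C@@H](C)C(=O)O/C=C1\OC(c2ccccc2)Oc2cc(OCc3ccccc3)cc(OCc3ccccc3)c21 | intermediate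
11 | (2R,3R)-5,7-bis(benzyloxy)-4-oxo-2-phenylchroman-3-yl (2R)-2-methylbutanoate | CC[C@@H](C)C(=O)O[C@H]1C(=O)c2c(OCc3ccccc3)cc(OCc3ccccc3)cc2O[C@@H]1c1ccccc1 | intermediate
12 | (2R,3R)-5,7-dihydroxy-4-oxo-2-phenylchroman-3-yl (2R)-2-methylbutanoate | CC[C@@H](C)C(=O)O[C@H]1C(=O)c2c(O)cc(O)cc2O[C@@H]1c1ccccc1 | target

Total steps: 6. Longest linear sequence: 6 steps (1 to 12).

**Steps most likely to fail**

Step 5. The ion pair may recombine without facial control (loose pairing, or a background path through adventitious achiral acid), the liberated enediol monoester may shift its acyl group before the C–C bond forms, or traces of water may hydrolyse the acetal. The fallback uses the established chalcone-epoxide route, sets out from ketone 2 and returns at 11. O-Methoxymethylation of the chelated phenol (NaH, MOMCl, DMF) would give 1-[2,4-bis(benzyloxy)-6-(methoxymethoxy)phenyl]ethanone F1. Claisen–Schmidt condensation with benzaldehyde (KOH, EtOH) would give the chalcone (E)-1-[2,4-bis(benzyloxy)-6-(methoxymethoxy)phenyl]-3-phenylprop-2-en-1-one F2. Juliá–Colonna epoxidation (poly-L-leucine, urea–H2O2, DBU, THF) would give [2,4-bis(benzyloxy)-6-(methoxymethoxy)phenyl][(2R,3S)-3-phenyloxiran-2-yl]methanone F3. Methanolic HCl would then remove the methoxymethyl group and let the phenol open the epoxide at the benzylic carbon with inversion, giving (2R,3R)-5,7-bis(benzyloxy)-3-hydroxy-2-phenylchroman-4-one F4. Steglich esterification of F4 with acid 6 (EDC·HCl, DMAP, CH2Cl2) returns to 11.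

Step 4. The enolate may be alkylated at carbon and give the racemic chromanone directly, the phenoxide may displace the carboxylate intramolecularly, the ester may migrate under base, or acetal formation may run between two molecules. The fallback reaches the enol acetal through the aldehyde oxidation level with known reactions, sets out from ketol 5 and returns at 10. Reduction with NaBH4 (MeOH, 0 °C) would give 1-[2,4-bis(benzyloxy)-6-hydroxyphenyl]ethane-1,2-diol F5. Benzal bromide 8 and Cs2CO3 (DMF) would bridge the phenol and the benzylic hydroxyl, the six-membered ring closing in preference to the seven-membered one, to give [5,7-bis(benzyloxy)-2-phenyl-4H-1,3-benzodioxin-4-yl]methanol F6. Dess–Martin oxidation would give 5,7-bis(benzyloxy)-2-phenyl-4H-1,3-benzodioxine-4-carbaldehyde F7. Its potassium enolate (KN(SiMe3)2, THF, −78 °C) would be acylated at oxygen with (2R)-2-methylbutanoyl chloride F8, made from acid 6 and oxalyl chloride, to return at 10.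

Step 3. Acylation may occur at the phenol alongside or instead of the primary hydroxyl. The fallback replaces selective acylation by exhaustive acylation and selective deacylation, sets out from ketol 5 and returns at 7. Excess acid 6 (2.5 equiv, EDC·HCl, DMAP 1 equiv, rt) would give the bis-ester 3,5-bis(benzyloxy)-2-({[(2R)-2-methylbutanoyl]oxy}acetyl)phenyl (2R)-2-methylbutanoate F9. Pyrrolidine (1.1 equiv, CH2Cl2, 0 °C) would then cleave only the activated aryl ester, returning to 7.

**Further compounds**
F1 | step 5 | 1-[2,4-bis(benzyloxy)-6-(methoxymethoxy)phenyl]ethanone | COCOc1cc(OCc2ccccc2)cc(OCc2ccccc2)c1C(C)=O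
F2 | step 5 | (E)-1-[2,4-bis(benzyloxy)-6-(methoxymethoxy)phenyl]-3-phenylprop-2-en-1-one | COCOc1cc(OCc2ccccc2)cc(OCc2ccccc2)c1C(=O)/C=C/c1ccccc1
F3 | step 5 | [2,4-bis(benzyloxy)-6-(methoxymethoxy)phenyl][(2R,3S)-3-phenyloxiran-2-yl]methanone | COCOc1cc(OCc2ccccc2)cc(OCc2ccccc2)c1C(=O)[C@@H]1O[C@H]1c1ccccc1
F4 | step 5 | (2R,3R)-5,7-bis(benzyloxy)-3-hydroxy-2-phenylchroman-4-one | O[C@H]1C(=O)c2c(OCc3ccccc3)cc(OCc3ccccc3)cc2O[C@@H]1c1ccccc1
F5 | step 4 | 1-[2,4-bis(benzyloxy)-6-hydroxyphenyl]ethane-1,2-diol (racemic) | OCC(O)c1c(O)cc(OCc2ccccc2)cc1OCc1ccccc1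
F6 | step 4 | [5,7-bis(benzyloxy)-2-phenyl-4H-1,3-benzodioxin-4-yl]methanol (diastereomer mixture) | OCC1OC(c2ccccc2)Oc2cc(OCc3ccccc3)cc(OCc3ccccc3)c21
F7 | step 4 | 5,7-bis(benzyloxy)-2-phenyl-4H-1,3-benzodioxine-4-carbaldehyde | O=CC1OC(c2ccccc2)Oc2cc(OCc3ccccc3)cc(OCc3ccccc3)c21
F8 | step 4 | (2R)-2-methylbutanoyl chloride | CC[C@@H](C)C(=O)Cl
F9 | step 3 | 3,5-bis(benzyloxy)-2-({[(2R)-2-methylbutanoyl]oxy}acetyl)phenyl (2R)-2-methylbutanoate | CC[C@@H](C)C(=O)OCC(=O)c1c(OC(=O)[C@H](C)CC)cc(OCc2ccccc2)cc1OCc1ccccc1
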